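**Remarks on the chemistry (assumptions)**
- Rings A to E are read along the chain from the phloroglucinol end. The ether oxygens sit on A-C4/B-C1, B-C6/C-C1, C-C4/D-C1 and D-C6/E-C1.
- The key-step partners and the key-step product were re-derived atom by atom from rings D and E of the target. They agree with it, so no structure is corrected.
- The design of the precursor is improved in handling only. The ylide is kept as its phosphonium chloride 14 and released in the flask, the chloromethyl ether 13 is never isolated, and the pyrylium ion is used as its tetrafluoroborate.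
- Compounds 1, 2, 6, 12, 19, 21 and 25 are taken as purchasable.

## Structural features

The target 30 (C30H22O18) is a linear chain of five benzene rings joined only by four diaryl ether oxygens. It has no C–C bond between rings and no stereocentre, so no question of neighbouring stereocentres arises. Ring A is a phloroglucinol etherified at the carbon between two hydroxyls. Rings B and D share one pattern: ether oxygens on the adjacent carbons C1 and C6, hydroxyls on C3, C4 and C5, and one hydrogen on C2. Ring C carries its two ether oxygens para to each other with hydroxyls on C3 and C5, and ring E is a 3,4,5-trihydroxyphenyl ether. The fourteen free hydroxyls, nine of them in pyrogallol arrays on rings B, D and E, make the free compound very polar and prone to autoxidation, above all in base; the diaryl ether bonds are robust. The real difficulty is C–O bond construction between electron-rich rings: nucleophilic aromatic substitution is not available, the ether oxygens on A-C4, C-C4, B-C6 and D-C6 each sit on a carbon with two ortho oxygen substituents, and the two neighbouring oxygens of rings B and D must be told apart. The key step uses the pattern of ring E: oxygens on E-C3, E-C4 and E-C5 and hydrogens on E-C2 and E-C6 are those of a 3,4,5-trimethoxypyrylium ion. Exchanging its ring oxygen for a ylide carbon that already carries the D-C6 ether oxygen builds ring E onto the hindered oxygen of ring D without an aryl halide or a metal catalyst.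

## Logic of the disconnections

**30 to 29.** The fourteen O–H bonds of 30 are traced back to O–CH3 bonds in 29. Methyl is the only ether group that the cation of 5 tolerates on its C4 oxygen, and it survives ylide, peracid, copper and palladium chemistry. All earlier compounds thereby become neutral and chromatographable. The forward step must cleave every methyl ether and none of the four diaryl ethers, and the product must be isolated without air.

**29 to 18 and 28.** The bond between C-C4 and the oxygen on D-C1 is cut. This separates blocks of similar size (two rings in 18, three in 28) and places the halogen on the symmetric ring C, where no regiochemical question arises. The forward step needs a C–O coupling at a carbon flanked by two methoxy groups, with an oxygen nucleophile that has one ortho substituent.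

**18 to 17.** The O–H bond of 18 goes back to an O–CH2Ph bond. The D-C1 oxygen has to be distinguishable from thirteen methyl ethers, and hydrogenolysis does that without touching anything else.

**17 to 14 and 5 (via 15 and 16).** Ring E is opened at E-C1–E-C2 and E-C1–E-C6. This removes E-C1 as a one-carbon unit that stays attached to the ether oxygen and leaves a five-carbon oxygen heterocycle with all three methoxy groups in place. The gain is that the ether on the doubly flanked D-C6 oxygen is carried through ready-made and no aryl halide of ring E is needed. The forward step demands attack of 15 at C2 and not C4 of 5, ring opening to 16, a second deprotonation and an intramolecular carbonyl olefination.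

**14 to 11 and 12 (via 13), 11 to 10.** The P–CH2 bond and then the O–CH2 bond are cut. The one-carbon unit is introduced as an O,S-acetal, so the reactive α-chloro ether 13 exists only transiently. The forward steps need S-selective chlorination in the presence of an electron-rich arene.

**10 to 8 (via 9), 8 to 7, 7 to 6.** The D-C6 oxygen is traced back to a formyl group (aryl migration to oxygen), the benzyl ether to the free hydroxyl, and the formyl carbon to a C–H bond of 6. Both ortho positions of 6 are equivalent, so the 1,2-dioxygen pattern of ring D is set without regiochemical risk. The demand is that the aryl group, not hydride, migrates in the oxidation.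

**5 to 4, 4 to 1 and 2 (via 3).** The O–CH3 bond on C4 of 5 is cut, then the two ring C–O bonds and the C2–C3 and C5–C6 bonds of 4. The heterocycle thus comes from a symmetric three-carbon ketone and two one-carbon units. The demand is a double condensation on 1.

**28 to 24 and 27, 27 to 25 (via 26).** The bond between C-C1 and the oxygen on B-C6 is cut. 27 has two different halogens, so the unhindered iodide can react first and the shielded bromide is kept for the final coupling. 27 is traced to 25 by cutting the C–I bond at the only sterically free C–H.

**24 to 22 (via 23), 22 to 20 and 21, 20 to 19.** The B-C6 hydroxyl is again traced back to a formyl group. In 22 that group activates the neighbouring C–Br bond of 20, so the hindered ether at A-C4 is made with ring A as the nucleophile (21) and an activated electrophile. 20 comes from 19 by cutting the C–CHO bond at the position between bromine and methoxy.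

## Other disconnections considered

**Alternative 1: ring B by squarate ring expansion.** The cut is through ring B at B-C2–B-C3; the ring is assembled from the four carbons of dimethyl squarate A1 and the two vinyl carbons of the ring A vinyl ether 2-(ethenyloxy)-1,3,5-trimethoxybenzene A2. In the forward direction, the α-metallated form of A2 adds to A1 to give the cyclobutenone A3. Heating opens A3 to a dienylketene whose 6π closure and tautomerisation would give the hydroquinone A4.
- In its favour: the hindered A-C4–O–B-C1 ether arrives as a simple vinyl ether, so no aryl coupling is needed on the ring A side. That is at least the equal of steps 10 to 12 of the chosen plan. The ring expansion is a well-precedented reaction type for alkoxy-substituted hydroquinones, and on that count it is better founded than the chosen key step. The substitution pattern of ring B is fixed by the mechanism.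
- Against it here: α-metallation of A2 must compete with lithiation between the methoxy groups of its aryl ring, which is the classic ortho-lithiation site, so a tin or halogen detour is likely. A4 is an electron-rich hydroquinone that should oxidise easily. Its two free hydroxyls (B-C3 and B-C6) must be differentiated before the more hindered one is arylated.
- Comparison: step economy up to the stage of 24 is about equal. The alternative leaves the B–C, C–D and D–E ethers untouched, so it can replace steps 10 to 12 but not the difficult coupling of step 15.

**Alternative 2: ring A folded from an aryloxy triketide.** The cut is at A-C4–A-C5. The open-chain ester A5 would cyclise under excess base by attack of the aryloxy-bearing C6 on the ester carbon to give the aryloxyphloroglucinol A6.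
- In its favour: the ether at A-C4 is made as an ordinary alkyl aryl ether by SN2 chemistry. That is better than any metal-catalysed coupling at this doubly flanked position, and ring A comes from very cheap carbon.
- Against it here: C6 is the least acidic carbon of A5 (C2 and C4 lie between carbonyls), so the closure needs a polyanion. Attack of the C5 enol oxygen on the ester to give the 2-pyranone A7 is the usual non-enzymatic fate of such chains. A6 would then need three O-methylations, in which C-methylation of the phloroglucinol can compete, plus debenzylation.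
- Comparison: steps 11 and 12 of the chosen plan reach the same ring A–ring B stage with an activated, regiochemically fixed coupling and fewer operations. The alternative is equal in its final substitution pattern and better in avoiding copper, but weaker in mechanistic control and longer by roughly two steps.

**Alternative 3: central ring C by convergent benzannulation.** The cuts are at C-C2–C-C3 and C-C1–C-C6, with the C-C3–C-C4 bond formed in the closing electrocyclisation. The ring A–ring B ethynyl ether A8 (from 24) and the ring D–ring E cyclobutenone A9 (from 18) would be heated together. A vinylketene forms from A9, adds to A8 and, after a second ring opening and 6π closure, gives the protected pentamer A10.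
- In its favour: it joins the two halves while creating ring C, and neither ether of ring C has to be made by coupling. On the most hindered bond this is better than the chosen plan, whose step 15 is its weakest conventional step. Regiochemistry follows from the mechanism, and the ethyl ether and free hydroxyl of A10 are both resolved in the final dealkylation, which is equal to the chosen end game.
- Against it here: aryl ethynyl ethers such as A8 are thermally delicate and need two further steps from 24, including a strong base that the acidic C–H positions of ring A may not tolerate. A9 needs about three steps from 18, and its C4–H next to an aryloxy group invites enolisation. A benzannulation with heteroatom substituents on both partners is less secure than the parent reaction.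
- Comparison: convergence is equal. The alternative is about three steps longer after 18 and 24 and places its least certain step on the two most advanced intermediates. It still needs the ring D–ring E ether, so it would complement rather than replace the chosen key step.

Key step: step 8

## Steps

Step 1
Reactants: 1 1,3-dimethoxypropan-2-one; 2 N,N-dimethylformamide dimethyl acetal
Product: 4 3,5-dimethoxy-4H-pyran-4-one, via bis-enaminone 3 (not isolated)
Conditions: 2 (3 equiv), neat, 110 °C, MeOH distilled off; then 1 M aq. HCl, THF, 50 °C
Reagents that add atoms: water, O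
Why: Double aminomethylenation of the two methoxy-activated CH2 groups gives the cross-conjugated bis-enaminone 3; acid hydrolyses one enaminone to the enol, whose oxygen adds to the other and expels Me2NH to close the 4-pyranone. This is the standard enaminone route to 3,5-disubstituted 4-pyranones.

Step 2
Reactants: 4 3,5-dimethoxy-4H-pyran-4-one
Product: 5 3,4,5-trimethoxypyrylium tetrafluoroborate
Conditions: Me3OBF4 (1.05 equiv), CH2Cl2, 23 °C; Et2O, filtration under Ar
Reagents that add atoms: trimethyloxonium tetrafluoroborate, C[O+](C)C.F[B-](F)(F)F
Why: O-Alkylation of the vinylogous ester carbonyl of a 4-pyranone by an oxonium salt gives the aromatic 4-alkoxypyrylium ion. The tetrafluoroborate avoids the explosion hazard of perchlorates and should precipitate cleanly.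

Step 3
Reactants: 6 3,4,5-trimethoxyphenol
Product: 7 2-hydroxy-4,5,6-trimethoxybenzaldehyde
Conditions: MgCl2, Et3N, (CH2O)n, MeCN, reflux
Reagents that add atoms: paraformaldehyde (formaldehyde), C=O
Why: Magnesium phenoxide-directed ortho-formylation: the bound phenoxide adds formaldehyde at the ortho carbon and a second formaldehyde oxidises the benzylic alkoxide by hydride transfer. Both ortho positions of 6 are equivalent, so one product is expected.

Step 4
Reactants: 7 2-hydroxy-4,5,6-trimethoxybenzaldehyde
Product: 8 2-(benzyloxy)-4,5,6-trimethoxybenzaldehyde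
Conditions: BnBr, K2CO3, DMF, 60 °C
Reagents that add atoms: benzyl bromide, BrCc1ccccc1
Why: Williamson etherification of the salicylaldehyde hydroxyl. The benzyl group marks the oxygen that becomes the D-C1 oxygen and is the only group later removable by hydrogenolysis.

Step 5
Reactants: 8 2-(benzyloxy)-4,5,6-trimethoxybenzaldehyde
Product: 10 6-(benzyloxy)-2,3,4-trimethoxyphenol, via aryl formate 9 (not isolated)
Conditions: mCPBA, NaHCO3, CH2Cl2, 0 to 23 °C; aq. Na2S2O3 wash; then K2CO3 (cat.), MeOH, 23 °C, Ar
Reagents that add atoms: 3-chloroperoxybenzoic acid, OOC(=O)c1cccc(Cl)c1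
Why: Baeyer–Villiger oxidation (Dakin type): the electron-rich di-ortho-alkoxyaryl group migrates in preference to hydride to give formate 9. The formate is methanolysed only after the peracid is destroyed, so the oxidisable phenol 10 never meets oxidant.

Step 6
Reactants: 10 6-(benzyloxy)-2,3,4-trimethoxyphenol
Product: 11 1-(benzyloxy)-3,4,5-trimethoxy-2-[(methylsulfanyl)methoxy]benzene
Conditions: ClCH2SMe, Cs2CO3, NaI (cat.), DMF, 50 °C
Reagents that add atoms: chloromethyl methyl sulfide, CSCCl
Why: SN2 O-alkylation of the caesium phenoxide by the α-chloro sulfide under iodide catalysis gives the O,S-acetal. The methylthiomethyl ether is a storable, non-volatile precursor of the chloromethyl ether.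

Step 7
Reactants: 11 1-(benzyloxy)-3,4,5-trimethoxy-2-[(methylsulfanyl)methoxy]benzene; 12 triphenylphosphine
Product: 14 {[6-(benzyloxy)-2,3,4-trimethoxyphenoxy]methyl}triphenylphosphonium chloride, via chloromethyl ether 13 (not isolated)
Conditions: SO2Cl2 (1.0 equiv), CH2Cl2, −78 to 0 °C; volatiles removed; then 12, toluene, 60 °C
Reagents that add atoms: sulfuryl chloride, ClS(Cl)(=O)=O
Why: Sulfuryl chloride chlorinates sulfur far faster than the arene at −78 °C and the chlorosulfonium ion fragments to 13 and MeSCl, the known conversion of methylthiomethyl ethers into chloromethyl ethers. 13 is consumed at once by SN2 quaternisation of 12 to the crystalline salt 14.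

Step 8
Reactants: 14 {[6-(benzyloxy)-2,3,4-trimethoxyphenoxy]methyl}triphenylphosphonium chloride; 5 3,4,5-trimethoxypyrylium tetrafluoroborate
Product: 17 1-(benzyloxy)-3,4,5-trimethoxy-2-(3,4,5-trimethoxyphenoxy)benzene, via aryloxymethylene ylide 15 (not isolated), via dienal phosphonium salt 16 (not isolated)
Conditions: KN(SiMe3)2 (1.0 equiv), THF, −78 °C; cannulated into 5 (1.2 equiv), THF, −78 to 0 °C; then KOt-Bu (1.1 equiv), 0 to 60 °C
Reagents that add atoms: none
Why: Proposed new method: KN(SiMe3)2 converts 14 into the α-aryloxy ylide 15, whose carbon should add to C2 of the cation of 5 to give a 2H-pyran that opens by thermal oxa-6π electrocyclic ring opening to the dienal phosphonium salt 16; KOt-Bu then forms a vinylogous phosphonium trienolate in which the C2–C3 and C4–C5 bonds can rotate, and intramolecular Wittig olefination of the aldehyde expels Ph3PO to give 17. The closest known reaction type is the conversion of 2,4,6-triarylpyrylium salts into benzenes by alkylidenetriphenylphosphoranes (and into nitroarenes by nitromethane); a 2,6-unsubstituted 4-alkoxypyrylium ion and an α-aryloxy ylide have not been shown in it. Ring E closes by 6-exo-trig attack of the ylide carbon E-C1 on the aldehyde carbon E-C6, the E-C1 to E-C2 bond having been made in the addition, and aromatisation makes the closure irreversible. No stereocentre remains: the phosphonium-bearing carbon of 16 and both alkene geometries are erased on aromatisation. The step needs attack at C2 and not C4, and addition and not electron transfer; C2 is the unhindered position next to the ring oxygen whereas C4 bears a methoxy group between two others, the three donor groups lower the reduction potential of the cation, and the C2 adduct is drained by ring opening. Inverse addition of 15 to a slight excess of 5 keeps free ylide away from the aldehyde of 16 and so suppresses intermolecular olefination, and the second base is added only when 15 is consumed.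

Step 9
Reactants: 17 1-(benzyloxy)-3,4,5-trimethoxy-2-(3,4,5-trimethoxyphenoxy)benzene
Product: 18 3,4,5-trimethoxy-2-(3,4,5-trimethoxyphenoxy)phenol
Conditions: H2 (1 atm), Pd/C (10 wt % Pd on carbon), EtOAc–MeOH, 23 °C
Reagents that add atoms: none
Why: Hydrogenolysis of the single benzyl ether over palladium. Methyl and diaryl ethers are inert, so only the D-C1 hydroxyl is freed.

Step 10
Reactants: 19 5-bromo-1,2,3-trimethoxybenzene
Product: 20 6-bromo-2,3,4-trimethoxybenzaldehyde
Conditions: LiN(i-Pr)2, THF, −78 °C; DMF, −78 °C; aq. HCl
Reagents that add atoms: N,N-dimethylformamide, CN(C)C=O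
Why: Directed ortho-lithiation: the C–H between bromine and a methoxy group is the most acidic site (the two are equivalent) and the amide base does not undergo halogen–metal exchange. The aryllithium is formylated by DMF below the temperature at which LiBr is lost.

Step 11
Reactants: 20 6-bromo-2,3,4-trimethoxybenzaldehyde; 21 2,4,6-trimethoxyphenol
Product: 22 2,3,4-trimethoxy-6-(2,4,6-trimethoxyphenoxy)benzaldehyde
Conditions: CuI (10 mol %), picolinic acid (20 mol %), K3PO4, DMSO, 90 °C, Ar
Reagents that add atoms: none
Why: Copper-catalysed Ullmann diaryl ether synthesis. The bromide of 20 is activated by the ortho-formyl group and has one ortho substituent only, and the picolinate ligand system is established for di-ortho-substituted phenols such as 21.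

Step 12
Reactants: 22 2,3,4-trimethoxy-6-(2,4,6-trimethoxyphenoxy)benzaldehyde
Product: 24 2,3,4-trimethoxy-6-(2,4,6-trimethoxyphenoxy)phenol, via aryl formate 23 (not isolated)
Conditions: mCPBA, NaHCO3, CH2Cl2, 0 °C; aq. Na2S2O3 wash; then K2CO3 (cat.), MeOH, 23 °C, Ar
Reagents that add atoms: 3-chloroperoxybenzoic acid, OOC(=O)c1cccc(Cl)c1
Why: Baeyer–Villiger oxidation and methanolysis as in step 5. The aryl group with ortho-methoxy and ortho-aryloxy donors migrates, which turns the activating formyl group into the B-C6 hydroxyl.

Step 13
Reactants: 25 2-bromo-1,3-dimethoxybenzene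
Product: 27 2-bromo-5-iodo-1,3-dimethoxybenzene, via arylboronate 26 (not isolated)
Conditions: [Ir(OMe)(cod)]2 (1.5 mol %), 4,4'-di-tert-butyl-2,2'-bipyridine (3 mol %), B2pin2, THF, 80 °C; then CuI (10 mol %), 1,10-phenanthroline (20 mol %), KI, MeOH–H2O, air, 80 °C
Reagents that add atoms: potassium iodide, [K+].[I-]; bis(pinacolato)diboron, CC1(C)OB(OC1(C)C)B1OC(C)(C)C(C)(C)O1 (boron of intermediate 26 only)
Why: Sterically controlled iridium-catalysed C–H borylation takes place at C5, the only C–H not ortho to a substituent. Copper-mediated iododeboronation of 26 in the same flask puts iodine on that carbon (a known one-pot borylation–halogenation sequence) and leaves the aryl bromide intact.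

Step 14
Reactants: 24 2,3,4-trimethoxy-6-(2,4,6-trimethoxyphenoxy)phenol; 27 2-bromo-5-iodo-1,3-dimethoxybenzene
Product: 28 2-bromo-1,3-dimethoxy-5-[2,3,4-trimethoxy-6-(2,4,6-trimethoxyphenoxy)phenoxy]benzene
Conditions: CuI (10 mol %), picolinic acid (20 mol %), K3PO4, DMSO, 90 °C, Ar
Reagents that add atoms: none
Why: Ullmann coupling of the hindered phenol 24 at the unhindered iodide of 27. The C–I bond should react well before the C–Br bond, which is shielded by two ortho-methoxy groups, so the bromide is kept for step 15.

Step 15
Reactants: 18 3,4,5-trimethoxy-2-(3,4,5-trimethoxyphenoxy)phenol; 28 2-bromo-1,3-dimethoxy-5-[2,3,4-trimethoxy-6-(2,4,6-trimethoxyphenoxy)phenoxy]benzene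
Product: 29 2-{2-[3,5-dimethoxy-4-[3,4,5-trimethoxy-2-(3,4,5-trimethoxyphenoxy)phenoxy]phenoxy]-3,4,5-trimethoxyphenoxy}-1,3,5-trimethoxybenzene (tetradecamethyl ether of 30)
Conditions: Pd(OAc)2 (5 mol %), t-BuXPhos (2-di-tert-butylphosphino-2',4',6'-triisopropylbiphenyl, 10 mol %), K3PO4, toluene, 100 °C, Ar
Reagents that add atoms: none
Why: Palladium-catalysed C–O cross-coupling (Buchwald–Hartwig etherification) with a bulky di-tert-butylbiarylphosphine. Such ligands allow oxidative addition of electron-rich aryl bromides, and ortho substituents on the aryl group speed C–O reductive elimination; phenol 18 has a single ortho substituent.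

Step 16
Reactants: 29 tetradecamethyl ether of 30
Product: 30 2-{2-[4-[3,4,5-trihydroxy-2-(3,4,5-trihydroxyphenoxy)phenoxy]-3,5-dihydroxyphenoxy]-3,4,5-trihydroxyphenoxy}benzene-1,3,5-triol
Conditions: BBr3 (40 equiv), CH2Cl2, −78 to 23 °C; MeOH, then degassed H2O, Ar; reversed-phase chromatography
Reagents that add atoms: none
Why: Exhaustive Lewis acid dealkylation of aryl methyl ethers: boron binds the oxygen and bromide attacks the methyl group by SN2. Diaryl ether C–O bonds are not cleaved because neither carbon is open to SN2, and solvolysis of the aryl borates under argon releases 30.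

## Compound list

1 | 1,3-dimethoxypropan-2-one | COCC(=O)COC | starting material
2 | N,N-dimethylformamide dimethyl acetal | COC(OC)N(C)C | starting material
3 | (1Z,4Z)-1,5-bis(dimethylamino)-2,4-dimethoxypenta-1,4-dien-3-one | CN(C)/C=C(\OC)C(=O)/C(OC)=C/N(C)C | intermediate
4 | 3,5-dimethoxy-4H-pyran-4-one | COc1cocc(OC)c1=O | intermediate
5 | 3,4,5-trimethoxypyrylium tetrafluoroborate | COc1c[o+]cc(OC)c1OC.F[B-](F)(F)F | intermediate
6 | 3,4,5-trimethoxyphenol | COc1cc(O)cc(OC)c1OC | starting material
7 | 2-hydroxy-4,5,6-trimethoxybenzaldehyde | COc1cc(O)c(C=O)c(OC)c1OC | intermediate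
8 | 2-(benzyloxy)-4,5,6-trimethoxybenzaldehyde | COc1cc(OCc2ccccc2)c(C=O)c(OC)c1OC | intermediate
9 | 2-(benzyloxy)-4,5,6-trimethoxyphenyl formate | COc1cc(OCc2ccccc2)c(OC=O)c(OC)c1OC | intermediate
10 | 6-(benzyloxy)-2,3,4-trimethoxyphenol | COc1cc(OCc2ccccc2)c(O)c(OC)c1OC | intermediate
11 | 1-(benzyloxy)-3,4,5-trimethoxy-2-[(methylsulfanyl)methoxy]benzene | COc1cc(OCc2ccccc2)c(OCSC)c(OC)c1OC | intermediate
12 | triphenylphosphine | c1ccc(cc1)P(c1ccccc1)c1ccccc1 | starting material
13 | 1-(benzyloxy)-2-(chloromethoxy)-3,4,5-trimethoxybenzene | COc1cc(OCc2ccccc2)c(OCCl)c(OC)c1OC | intermediate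
14 | {[6-(benzyloxy)-2,3,4-trimethoxyphenoxy]methyl}triphenylphosphonium chloride | COc1cc(OCc2ccccc2)c(OC[P+](c2ccccc2)(c2ccccc2)c2ccccc2)c(OC)c1OC.[Cl-] | intermediate
15 | {[6-(benzyloxy)-2,3,4-trimethoxyphenoxy]methylidene}triphenylphosphorane | COc1c(OC)c(OC)cc(OCc2ccccc2)c1OC=P(c1ccccc1)(c1ccccc1)c1ccccc1 | intermediate
16 | racemic [(2Z,4Z)-1-[6-(benzyloxy)-2,3,4-trimethoxyphenoxy]-3,4,5-trimethoxy-6-oxohexa-2,4-dien-1-yl]triphenylphosphonium tetrafluoroborate (isomer expected from outward rotation) | O=C/C(OC)=C(OC)\C(OC)=C\C(Oc1c(OCc2ccccc2)cc(OC)c(OC)c1OC)[P+](c1ccccc1)(c1ccccc1)c1ccccc1.F[B-](F)(F)F | intermediate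
17 | 1-(benzyloxy)-3,4,5-trimethoxy-2-(3,4,5-trimethoxyphenoxy)benzene | COc1cc(Oc2c(OCc3ccccc3)cc(OC)c(OC)c2OC)cc(OC)c1OC | intermediate
18 | 3,4,5-trimethoxy-2-(3,4,5-trimethoxyphenoxy)phenol | COc1cc(Oc2c(O)cc(OC)c(OC)c2OC)cc(OC)c1OC | intermediate
19 | 5-bromo-1,2,3-trimethoxybenzene | COc1cc(Br)cc(OC)c1OC | starting material
20 | 6-bromo-2,3,4-trimethoxybenzaldehyde | COc1cc(Br)c(C=O)c(OC)c1OC | intermediate
21 | 2,4,6-trimethoxyphenol | COc1cc(OC)c(O)c(OC)c1 | starting material
22 | 2,3,4-trimethoxy-6-(2,4,6-trimethoxyphenoxy)benzaldehyde | COc1cc(Oc2c(OC)cc(OC)cc2OC)c(C=O)c(OC)c1OC | intermediate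
23 | 2,3,4-trimethoxy-6-(2,4,6-trimethoxyphenoxy)phenyl formate | COc1cc(Oc2c(OC)cc(OC)cc2OC)c(OC=O)c(OC)c1OC | intermediate
24 | 2,3,4-trimethoxy-6-(2,4,6-trimethoxyphenoxy)phenol | COc1cc(Oc2c(OC)cc(OC)cc2OC)c(O)c(OC)c1OC | intermediate
25 | 2-bromo-1,3-dimethoxybenzene | COc1cccc(OC)c1Br | starting material
26 | 2-(4-bromo-3,5-dimethoxyphenyl)-4,4,5,5-tetramethyl-1,3,2-dioxaborolane | COc1cc(cc(OC)c1Br)B1OC(C)(C)C(C)(C)O1 | intermediate
27 | 2-bromo-5-iodo-1,3-dimethoxybenzene | COc1cc(I)cc(OC)c1Br | intermediate
28 | 2-bromo-1,3-dimethoxy-5-[2,3,4-trimethoxy-6-(2,4,6-trimethoxyphenoxy)phenoxy]benzene | COc1cc(Oc2c(OC)cc(OC)cc2OC)c(Oc2cc(OC)c(Br)c(OC)c2)c(OC)c1OC | intermediate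
29 | 2-{2-[3,5-dimethoxy-4-[3,4,5-trimethoxy-2-(3,4,5-trimethoxyphenoxy)phenoxy]phenoxy]-3,4,5-trimethoxyphenoxy}-1,3,5-trimethoxybenzene | COc1cc(OC)c(Oc2cc(OC)c(OC)c(OC)c2Oc2cc(OC)c(Oc3cc(OC)c(OC)c(OC)c3Oc3cc(OC)c(OC)c(OC)c3)c(OC)c2)c(OC)c1 | intermediate
30 | 2-{2-[4-[3,4,5-trihydroxy-2-(3,4,5-trihydroxyphenoxy)phenoxy]-3,5-dihydroxyphenoxy]-3,4,5-trihydroxyphenoxy}benzene-1,3,5-triol (CNP0273977.0) | Oc1cc(O)c(Oc2cc(O)c(O)c(O)c2Oc2cc(O)c(Oc3cc(O)c(O)c(O)c3Oc3cc(O)c(O)c(O)c3)c(O)c2)c(O)c1 | target

## Step count and least certain steps

Total: 16 steps. Longest linear sequence: 9 steps (steps 3, 4, 5, 6, 7, 8, 9, 15, 16, from 6 to 30).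

**Step 8 (key step, proposed new method).**
- What may go wrong: addition of the ylide at C4 followed by loss of methoxide; single-electron transfer from the ylide to the cation with radical coupling; hydrolysis of the cation by traces of water; intermolecular olefination of the aldehyde of 16; or a ring closure that stalls because the delocalised ylide is too stabilised.
- Fallback (known chemistry): it sets out from 10 and 19 and comes back at 17. Copper-catalysed Ullmann coupling (CuI, picolinic acid, K3PO4, DMSO, 110 °C) joins the di-ortho-substituted phenol 10 to the unhindered aryl bromide 19. This gives 17 directly, with ring E bought and not built, and makes 5, 11 and 14 unnecessary. No new compound is formed.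

**Step 15.**
- What may go wrong: slow oxidative addition or slow C–O reductive elimination at the doubly ortho-substituted, very electron-rich bromide, which would lead to hydrodebromination or recovered partners.
- Fallback: it sets out from 18 and comes back at 29, using 24 directly in place of 28. Nucleophilic aromatic substitution of 2-fluoro-1,3-dimethoxy-5-nitrobenzene by the phenoxide of 18 (K2CO3, DMF, 100 °C) gives 1,3-dimethoxy-5-nitro-2-[3,4,5-trimethoxy-2-(3,4,5-trimethoxyphenoxy)phenoxy]benzene F1. Reduction (Fe, NH4Cl, EtOH–H2O) gives 3,5-dimethoxy-4-[3,4,5-trimethoxy-2-(3,4,5-trimethoxyphenoxy)phenoxy]aniline F2. Diazotisation and iodide exchange (NaNO2, TsOH, KI, MeCN) give 5-iodo-1,3-dimethoxy-2-[3,4,5-trimethoxy-2-(3,4,5-trimethoxyphenoxy)phenoxy]benzene F3. F3 is an unhindered iodide and is coupled with 24 under the conditions of step 14 to give 29. The hindered ether is then made on an activated ring, at the cost of two extra steps.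

**Step 7.**
- What may go wrong: ring chlorination or sulfenylation of the electron-rich arene by SO2Cl2 or MeSCl at its one free position, and hydrolysis of 13 by moisture before quaternisation.
- Fallback: it sets out from 10 and comes back at 15. O-Alkylation with bromomethyl acetate (K2CO3, acetone) gives [6-(benzyloxy)-2,3,4-trimethoxyphenoxy]methyl acetate F4. Ionisation of this O,O-acetal with Me3SiOTf in the presence of 12 (CH2Cl2, 0 °C), the way α-alkoxyalkylphosphonium salts are made from acetals, gives {[6-(benzyloxy)-2,3,4-trimethoxyphenoxy]methyl}triphenylphosphonium trifluoromethanesulfonate F5. F5 is deprotonated to 15 exactly as 14 is in step 8. No electrophilic chlorine is involved.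

**Step 16.**
- What may go wrong: incomplete dealkylation because partly cleaved borates precipitate, and oxidative degradation of the pyrogallol units during work-up and chromatography.
- Fallback: it sets out from 29 and comes back at 30. After the BBr3 treatment and methanol quench the crude polyphenol is not purified but peracetylated (Ac2O, pyridine) to the tetradecaacetate of 30 F6. F6 is air-stable and can be purified on silica, which also removes partly methylated material. Acid methanolysis (HCl generated from AcCl in degassed MeOH) then releases 30 without base.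

**Step 1.**
- What may go wrong: the second aminomethylenation stalls at the mono-enaminone, which is a vinylogous amide with a less acidic CH2 group, and the amine-rich mixture gives tar on acidification.
- Fallback: it sets out from 1 and comes back at 4. Double Claisen formylation with ethyl formate and NaOMe (THF, 0 °C) gives 1,5-dihydroxy-2,4-dimethoxypenta-1,4-dien-3-one F7 as its disodium salt, which cyclises with loss of water on treatment with aqueous HCl. This is the classical formylation route to 3,5-disubstituted 4-pyranones.

## Further compounds

F0 | step 8 | none | none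
F1 | step 15 | 1,3-dimethoxy-5-nitro-2-[3,4,5-trimethoxy-2-(3,4,5-trimethoxyphenoxy)phenoxy]benzene | COc1cc(cc(OC)c1Oc1cc(OC)c(OC)c(OC)c1Oc1cc(OC)c(OC)c(OC)c1)[N+](=O)[O-]
F2 | step 15 | 3,5-dimethoxy-4-[3,4,5-trimethoxy-2-(3,4,5-trimethoxyphenoxy)phenoxy]aniline | COc1cc(N)cc(OC)c1Oc1cc(OC)c(OC)c(OC)c1Oc1cc(OC)c(OC)c(OC)c1
F3 | step 15 | 5-iodo-1,3-dimethoxy-2-[3,4,5-trimethoxy-2-(3,4,5-trimethoxyphenoxy)phenoxy]benzene | COc1cc(I)cc(OC)c1Oc1cc(OC)c(OC)c(OC)c1Oc1cc(OC)c(OC)c(OC)c1
F4 | step 7 | [6-(benzyloxy)-2,3,4-trimethoxyphenoxy]methyl acetate | COc1cc(OCc2ccccc2)c(OCOC(C)=O)c(OC)c1OC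
F5 | step 7 | {[6-(benzyloxy)-2,3,4-trimethoxyphenoxy]methyl}triphenylphosphonium trifluoromethanesulfonate | COc1cc(OCc2ccccc2)c(OC[P+](c2ccccc2)(c2ccccc2)c2ccccc2)c(OC)c1OC.[O-]S(=O)(=O)C(F)(F)F
F6 | step 16 | tetradecaacetate of 30 | CC(=O)Oc1cc(OC(C)=O)c(Oc2cc(OC(C)=O)c(OC(C)=O)c(OC(C)=O)c2Oc2cc(OC(C)=O)c(Oc3cc(OC(C)=O)c(OC(C)=O)c(OC(C)=O)c3Oc3cc(OC(C)=O)c(OC(C)=O)c(OC(C)=O)c3)c(OC(C)=O)c2)c(OC(C)=O)c1
F7 | step 1 | 1,5-dihydroxy-2,4-dimethoxypenta-1,4-dien-3-one (bis-enol of 2,4-dimethoxy-3-oxopentanedial, formed as the disodium salt) | OC=C(OC)C(=O)C(OC)=CO
A1 | alternative 1 | dimethyl squarate (3,4-dimethoxycyclobut-3-ene-1,2-dione) | COC1=C(OC)C(=O)C1=O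
A2 | alternative 1 | 2-(ethenyloxy)-1,3,5-trimethoxybenzene | C=COc1c(OC)cc(OC)cc1OC
A3 | alternative 1 | racemic 4-hydroxy-2,3-dimethoxy-4-[1-(2,4,6-trimethoxyphenoxy)ethenyl]cyclobut-2-en-1-one | COC1=C(OC)C(O)(C(=C)Oc2c(OC)cc(OC)cc2OC)C1=O
A4 | alternative 1 | 2,3-dimethoxy-5-(2,4,6-trimethoxyphenoxy)benzene-1,4-diol | COc1c(O)cc(Oc2c(OC)cc(OC)cc2OC)c(O)c1OC
A5 | alternative 2 | methyl 6-[2-(benzyloxy)-3,4,5-trimethoxyphenoxy]-3,5-dioxohexanoate | COC(=O)CC(=O)CC(=O)COc1cc(OC)c(OC)c(OC)c1OCc1ccccc1
A6 | alternative 2 | 2-[2-(benzyloxy)-3,4,5-trimethoxyphenoxy]benzene-1,3,5-triol | Oc1cc(O)c(Oc2cc(OC)c(OC)c(OC)c2OCc2ccccc2)c(O)c1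
A7 | alternative 2 | 6-{[2-(benzyloxy)-3,4,5-trimethoxyphenoxy]methyl}-4-hydroxy-2H-pyran-2-one | O=c1cc(O)cc(COc2cc(OC)c(OC)c(OC)c2OCc2ccccc2)o1
A8 | alternative 3 | 1-(ethynyloxy)-2,3,4-trimethoxy-6-(2,4,6-trimethoxyphenoxy)benzene | C#COc1c(Oc2c(OC)cc(OC)cc2OC)cc(OC)c(OC)c1OC
A9 | alternative 3 | racemic 3-ethoxy-4-[3,4,5-trimethoxy-2-(3,4,5-trimethoxyphenoxy)phenoxy]cyclobut-2-en-1-one | CCOC1=CC(=O)C1Oc1cc(OC)c(OC)c(OC)c1Oc1cc(OC)c(OC)c(OC)c1
A10 | alternative 3 | protected pentamer with ring C as 3-hydroxy-5-ethoxy and all other hydroxyls methylated | COc1cc(OC)c(Oc2cc(OC)c(OC)c(OC)c2Oc2cc(O)c(Oc3cc(OC)c(OC)c(OC)c3Oc3cc(OC)c(OC)c(OC)c3)c(OCC)c2)c(OC)c1
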